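**Retrosynthetic overview**

1. Target 29 ⇐ lactol 28 (enol ether made last by dehydration) ⇐ enone 27 by acid-triggered 5-endo oxa-Michael closure (O on C13 to C9, spiro oxolan-3-one) ⇐ C9 propargylic acetate 26 (Meyer–Schuster transposition) ⇐ ketone 16 + alkyne 23 (C9–C11 bond).
2. Alkyne 23 (C11–C16, carries the C13 stereocenter) ⇐ Sharpless epoxide 20 + 1,3-dithiane (C15).
3. Ketone 16 ⇐ keto lactone 14 (C4 methylation under lactone control, C3 ketal) ⇐ trans-dione 12 (C6 reduction, 19,6β-lactonisation that expels the auxiliary) ⇐ cis adduct 10 (hydrogenation, C5 epimerisation through the C6 ketone).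
4. Adduct 10 ⇐ Diels–Alder union forming C1–C10 and C4–C5 from siloxydiene amide 8 (C1–C4, C19) and 2,6-dimethyl-1,4-benzoquinone 9 (C5–C10, C17, C20). Enabling feature: ring B carries oxygen at C6 and C9 (1,4) and methyls at C8 and C10, a latent 2,6-dimethylbenzoquinone; ring A carries the C3 ketone next to C4 bearing the C19 carboxyl, a latent 3-siloxypenta-2,4-dienoic acid diene; the C6 carbonyl left by the quinone lets C5 be epimerised to the trans ring fusion.
5. Ring order: ring B (preformed in 9) → ring A (Diels–Alder) → γ-lactone → side-chain oxolane (as methyl glycoside) → spiro furanone → dihydrofuran unsaturation.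

Key step: step 5

Remark: locants and α/β are those of the labdane skeleton of the target (ring A = C1–C5, C10; ring B = C5–C10; C17 on C8; C18 and C19 on C4; C20 on C10; side chain C11–C16).
Remark: (2S,5S)-2,5-dimethylpyrrolidine is taken as a purchasable amine.

**Step 1**
Reactants: 1 (2S,5S)-2,5-dimethylpyrrolidine
Product: 2 N-acetyl-(2S,5S)-2,5-dimethylpyrrolidine
Conditions: Ac2O, CH2Cl2, 0 °C to rt
Reagents that add atoms: acetic anhydride CC(=O)OC(C)=O
Why: N-acylation of a secondary amine by an anhydride installs the two carbons that become C19 and C4 and touches no stereocenter.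

**Step 2**
Reactants: 2 N-acetyl-(2S,5S)-2,5-dimethylpyrrolidine; 3 acrolein
Product: 5 3-hydroxypent-4-enamide of the auxiliary (3RS), via lithium enolate 4 (not isolated)
Conditions: LiN(iPr)2, THF, −78 °C; then 3; then aqueous NH4Cl
Reagents that add atoms: none
Why: Aldol addition of an amide lithium enolate to an enal proceeds 1,2 at −78 °C; the new carbinol center needs no control because it is oxidised in the next step.

**Step 3**
Reactants: 5 3-hydroxypent-4-enamide of the auxiliary
Product: 6 vinyl β-keto amide (pent-4-ene-1,3-dione amide)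
Conditions: Dess–Martin periodinane, CH2Cl2, 0 °C to rt, used crude
Reagents that add atoms: none
Why: Dess–Martin oxidation of a secondary allylic alcohol gives the vinyl ketone under non-basic conditions that avoid self-Michael addition; no stereocenter is formed.

**Step 4**
Reactants: 6 vinyl β-keto amide
Product: 8 (2Z)-3-(tert-butyldimethylsilyloxy)penta-2,4-dienamide of the auxiliary, via sodium enolate 7 (not isolated)
Conditions: NaN(SiMe3)2, THF, −78 °C; then TBSOTf, −78 °C
Reagents that add atoms: tert-butyldimethylsilyl trifluoromethanesulfonate CC(C)(C)[Si](C)(C)OS(=O)(=O)C(F)(F)F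
Why: O-silylation of a chelated β-dicarbonyl sodium enolate traps the U-shaped enolate, which should give the Z enol ether (silyloxy cis to the amide carbonyl, amide trans to the vinyl group) needed for an s-cis diene.

**Step 5**
Reactants: 8 (2Z)-3-(tert-butyldimethylsilyloxy)penta-2,4-dienamide of the auxiliary; 9 2,6-dimethyl-1,4-benzoquinone
Product: 10 cis-fused Diels–Alder adduct (ring B ene-dione; 3-silyl enol ether; 4α-carboxamide; 5β-H; 10β-CH3)
Conditions: PhMe, 70 °C, BHT (cat.), dark, slight excess of 9
Reagents that add atoms: none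
Why: The step is a concerted, asynchronous, normal-electron-demand [4+2] cycloaddition in which the silyloxy-raised HOMO of diene 8 (largest coefficient at C4) meets the LUMO of quinone 9, and the closest known reaction type is the thermal Diels–Alder reaction of 2-silyloxy-1,3-dienes with methyl-substituted 1,4-benzoquinones that installs an angular methyl group. Ring A (C1–C5, C10) is closed by an intermolecular suprafacial–suprafacial six-membered [4+2] closure onto the preformed ring B, and no other ring forms. C10 is set absolutely by the auxiliary: with the amide carbonyl held s-cis to the C3–O bond, the (2S,5S)-pyrrolidine places the methyl group of its ring carbon nearest C4 over the Re face of C4, so the quinone should add to the Si face through the endo transition state (ring B under C2–C3), which corresponds to the 10β-methyl, C1-α arrangement of the target. C5 (H cis to C20) follows from suprafacial addition to the quinone C=C and C4 (carboxamide trans to C20) from the Z enol ether geometry plus the endo rule, and both are provisional because C5 is α to the C6 carbonyl and C4 becomes α to the C3 ketone. The step needs regioselectivity (C4 to the quinone CH carbon, C1 to the methyl-bearing carbon), which is secured because the nucleophilic and more substituted diene terminus pairs with the unsubstituted carbon β to the carbonyl flanked by the two methyl groups and thereby avoids a bond between two fully substituted carbons; it also needs mono-addition, which the lower dienophilicity of the remaining trisubstituted ene-dione secures, and the two C=C bonds of 9 are equivalent so no site issue arises.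

**Step 6**
Reactants: 10 cis-fused Diels–Alder adduct
Product: 12 trans-fused dione (5α-H; 8α-CH3), via cis-fused dione 11 (not isolated)
Conditions: H2 (1 atm), Pd/C (palladium on carbon), EtOAc, rt; filter; DBU (0.3 equiv), CH2Cl2, rt
Reagents that add atoms: none
Why: Catalytic hydrogenation reduces the electron-poor ene-dione C7=C8 and spares the silyl enol ether, and base equilibration through the C6 and C9 enols should then give the thermodynamic trans ring fusion (5α-H, anti to the angular methyl) and the equatorial 8α-methyl.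

**Step 7**
Reactants: 12 trans-fused dione
Product: 14 4α-H keto lactone (3,9-dioxo-19,6β-olide), via 6β-hydroxy amide 13 (not isolated)
Conditions: NaBH4, MeOH–CH2Cl2, −40 °C; then 2 M aqueous HCl, THF, 50 °C
Reagents that add atoms: none
Why: Hydride reduction takes the less hindered C6 ketone (C9 is flanked by quaternary C10 and substituted C8) from the α face because the axial C10 methyl blocks the β face, giving the axial 6β-alcohol; aqueous acid then cleaves the silyl enol ether, the β-keto amide epimerises at C4 through its enol, and the 1,3-diaxial 6β-OH and C19 carbonyl lactonise by N-to-O acyl transfer with release of the auxiliary.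

**Step 8**
Reactants: 14 4α-H keto lactone
Product: 15 4α-methyl diketo lactone
Conditions: MeI, K2CO3, acetone, rt
Reagents that add atoms: iodomethane CI
Why: C-alkylation of a β-keto lactone enolate installs C18, and the methyl can only enter from the α face because the cis-fused lactone holds C19 on the β face, which sets the C4 quaternary center.

**Step 9**
Reactants: 15 4α-methyl diketo lactone
Product: 16 3,3-ethylenedioxy ketal (9-ketone free)
Conditions: HOCH2CH2OH, TsOH·H2O (cat.), PhH, reflux, Dean–Stark
Reagents that add atoms: ethane-1,2-diol OCCO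
Why: Acid-catalysed ketalisation should select the C3 ketone over the C9 ketone, which is shielded on both sides by C10 (quaternary) and C8 (methyl-bearing); no stereocenter changes.

**Step 10**
Reactants: 17 2-bromoprop-2-en-1-ol; 18 ethynyltrimethylsilane
Product: 19 2-methylidene-4-(trimethylsilyl)but-3-yn-1-ol
Conditions: PdCl2(PPh3)2 (2 mol %), CuI (4 mol %), Et3N, THF, rt
Reagents that add atoms: none
Why: Sonogashira coupling of a vinyl bromide with a terminal alkyne builds the C11–C12–C13 enyne with C14 and C16 attached; no stereocenter is formed.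

**Step 11**
Reactants: 19 2-methylidene-4-(trimethylsilyl)but-3-yn-1-ol
Product: 20 (R)-{2-[(trimethylsilyl)ethynyl]oxiran-2-yl}methanol
Conditions: Ti(OiPr)4 (10 mol %), D-(−)-diisopropyl tartrate (12 mol %), t-BuOOH, 4 Å molecular sieves, CH2Cl2, −20 °C
Reagents that add atoms: tert-butyl hydroperoxide CC(C)(C)OO
Why: Sharpless asymmetric epoxidation of a 2-substituted allylic alcohol sets C13, and the D-(−)-tartrate is expected to deliver oxygen to the face that gives the (R)-epoxide, by analogy with (R)-2-methylglycidol from the same tartrate.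

**Step 12**
Reactants: 20 (R)-{2-[(trimethylsilyl)ethynyl]oxiran-2-yl}methanol
Product: 21 (2R)-2-(1,3-dithian-2-ylmethyl)-4-(trimethylsilyl)but-3-yne-1,2-diol
Conditions: n-BuLi (1.0 equiv), THF, −78 °C; then 2-lithio-1,3-dithiane (from 1,3-dithiane and n-BuLi, 1.5 equiv), THF, −30 to 0 °C; then aqueous NH4Cl
Reagents that add atoms: 1,3-dithiane C1CSCSC1
Why: Opening of the epoxide at its CH2 terminus by a dithiane anion adds C15 at the aldehyde oxidation level without touching C13, and the possible alkoxide-induced epoxide migration is degenerate here (it regenerates the same enantiomer) so no erosion is expected.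

**Step 13**
Reactants: 21 (2R)-2-(1,3-dithian-2-ylmethyl)-4-(trimethylsilyl)but-3-yne-1,2-diol
Product: 22 (3R)-5-methoxy-3-[(trimethylsilyl)ethynyl]oxolan-3-ol (anomer mixture)
Conditions: PhI(O2CCF3)2, MeOH, MeCN, 0 °C to rt
Reagents that add atoms: methanol CO
Why: Oxidative dithioacetal cleavage by a hypervalent iodine reagent in methanol gives the oxocarbenium ion, which the primary C16 hydroxyl traps as the five-membered methyl glycoside (the tertiary hydroxyl would have to form a four-membered ring); the anomeric center is irrelevant and C13 is untouched.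

**Step 14**
Reactants: 22 (3R)-5-methoxy-3-[(trimethylsilyl)ethynyl]oxolan-3-ol
Product: 23 triethylsilyl ether of 22
Conditions: TESOTf, 2,6-lutidine, CH2Cl2, −78 to 0 °C
Reagents that add atoms: triethylsilyl trifluoromethanesulfonate CC[Si](CC)(CC)OS(=O)(=O)C(F)(F)F
Why: Silyl triflate silylation protects the tertiary propargylic hydroxyl so that only the C9 oxygen will carry an acyl group later; no stereocenter changes.

**Step 15**
Reactants: 23 triethylsilyl ether of 22; 16 3,3-ethylenedioxy ketal
Product: 26 C9 propargylic acetate (9α-alkynyl; 9β-OAc expected), via lithium acetylide 24 (not isolated), via lithium C9-alkoxide 25 (not isolated)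
Conditions: MeLi·LiBr (0.95 equiv per 23), THF, 0 °C to rt; then LaCl3·2LiCl (30 mol %) and 16, −78 to −20 °C; then Ac2O, −20 °C to rt
Reagents that add atoms: acetic anhydride CC(=O)OC(C)=O
Why: Methyllithium cleaves the alkynyl–silicon bond to the lithium acetylide, which undergoes lanthanum-assisted 1,2-addition to the only free ketone (C3 is ketalised and the neopentylic lactone carbonyl is shielded), axial attack from the α face anti to the C10 methyl being expected but inconsequential because C9 is re-formed later, and the hindered tertiary alkoxide is acetylated in situ.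

**Step 16**
Reactants: 26 C9 propargylic acetate
Product: 27 C9=C11 enone (12-ketone; E expected)
Conditions: Ph3PAuNTf2 (5 mol %), wet butan-2-one, rt
Reagents that add atoms: none
Why: Monovalent-gold-catalysed [3,3]-acyloxy shift of the propargylic acetate to the allenyl acetate followed by hydrolysis is a Meyer–Schuster-type transposition that places the carbonyl on C12, and it is regio-defined because only the C9 oxygen is acylated; no stereocenter is formed and the alkene geometry does not matter.

**Step 17**
Reactants: 27 C9=C11 enone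
Product: 28 spiro lactol (3,12-dione; 9α,13-epoxide; C15 hemiacetal)
Conditions: 3 M aqueous HCl, THF, 45 °C
Reagents that add atoms: water O
Why: Aqueous acid removes the silyl ether, the ketal and the methyl glycoside, and the freed C13 hydroxyl adds to the protonated β,β-disubstituted enone (acid-promoted 5-endo oxa-Michael cyclisation of an α′-hydroxy enone to an oxolan-3-one, with tertiary cation character at C9); oxygen should enter C9 axially from the α face anti to the axial C10 methyl, giving 9α-O with C11 equatorial, which is also the expected thermodynamic outcome of this reversible addition, while C13 keeps its configuration.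

**Step 18**
Reactants: 28 spiro lactol
Product: 29 target CNP0143138.1
Conditions: MsCl, Et3N, CH2Cl2, 0 to 40 °C
Reagents that add atoms: none
Why: Sulfonylation of the lactol hydroxyl and base-mediated elimination toward C14 (the only β-hydrogens) is the glycal-type dehydration of 2-deoxy lactols and gives the C14=C15 enol ether without touching any stereocenter.

**Compound list**

1 | (2S,5S)-2,5-dimethylpyrrolidine | C[C@H]1CC[C@H](C)N1 | starting material
2 | 1-[(2S,5S)-2,5-dimethylpyrrolidin-1-yl]ethan-1-one | CC(=O)N1[C@@H](C)CC[C@@H]1C | intermediate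
3 | acrolein (prop-2-enal) | C=CC=O | starting material
4 | lithium enolate of 2 | [Li]OC(=C)N1[C@@H](C)CC[C@@H]1C | intermediate
5 | 1-[(2S,5S)-2,5-dimethylpyrrolidin-1-yl]-3-hydroxypent-4-en-1-one (3RS) | C=CC(O)CC(=O)N1[C@@H](C)CC[C@@H]1C | intermediate
6 | 1-[(2S,5S)-2,5-dimethylpyrrolidin-1-yl]pent-4-ene-1,3-dione | C=CC(=O)CC(=O)N1[C@@H](C)CC[C@@H]1C | intermediate
7 | sodium (Z)-enolate of 6 | C=C/C(O[Na])=C/C(=O)N1[C@@H](C)CC[C@@H]1C | intermediate
8 | (2Z)-3-[(tert-butyldimethylsilyl)oxy]-1-[(2S,5S)-2,5-dimethylpyrrolidin-1-yl]penta-2,4-dien-1-one | C=C/C(O[Si](C)(C)C(C)(C)C)=C/C(=O)N1[C@@H](C)CC[C@@H]1C | intermediate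
9 | 2,6-dimethyl-1,4-benzoquinone | CC1=CC(=O)C=C(C)C1=O | starting material
10 | cis-fused Diels–Alder adduct: 3-OTBS Δ2 enol ether, 4α-C(=O)N-auxiliary (4β-H), 5β-H, 10β-CH3, 6,9-dione, Δ7 with 8-CH3 | C[C@H]1CC[C@H](C)N1C(=O)[C@@H]2C(O[Si](C)(C)C(C)(C)C)=CC[C@]3(C)C(=O)C(C)=CC(=O)[C@H]23 | intermediate
11 | cis-fused dione: 10 with C7–C8 saturated, 8α-CH3 expected | C[C@H]1CC[C@H](C)N1C(=O)[C@@H]2C(O[Si](C)(C)C(C)(C)C)=CC[C@]3(C)C(=O)[C@H](C)CC(=O)[C@H]23 | intermediate
12 | trans-fused dione: 5α-H, 8α-CH3, 10β-CH3, 4α-carboxamide, 3-OTBS Δ2, 6,9-dione | C[C@H]1CC[C@H](C)N1C(=O)[C@@H]2C(O[Si](C)(C)C(C)(C)C)=CC[C@]3(C)C(=O)[C@H](C)CC(=O)[C@@H]23 | intermediate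
13 | 6β-hydroxy amide: 12 with 6β-OH, 9-ketone kept | C[C@H]1CC[C@H](C)N1C(=O)[C@@H]2C(O[Si](C)(C)C(C)(C)C)=CC[C@]3(C)C(=O)[C@H](C)C[C@@H](O)[C@@H]23 | intermediate
14 | keto lactone: 4α-H, 5α-H, 8α-CH3, 10β-CH3, 3,9-dione, 19,6β-olide (C18 absent) | C[C@@H]1C[C@H]2OC(=O)[C@H]3C(=O)CC[C@@](C)([C@@H]23)C1=O | intermediate
15 | diketo lactone: 14 with 4α-CH3 | C[C@@H]1C[C@H]2OC(=O)[C@@]3(C)C(=O)CC[C@@](C)([C@@H]23)C1=O | intermediate
16 | 3,3-ethylenedioxy ketal of 15, 9-ketone free | C[C@@H]1C[C@H]2OC(=O)[C@@]3(C)C4(OCCO4)CC[C@@](C)([C@@H]23)C1=O | intermediate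
17 | 2-bromoprop-2-en-1-ol | OCC(Br)=C | starting material
18 | ethynyltrimethylsilane | C#C[Si](C)(C)C | starting material
19 | 2-methylidene-4-(trimethylsilyl)but-3-yn-1-ol | OCC(=C)C#C[Si](C)(C)C | intermediate
20 | (R)-{2-[(trimethylsilyl)ethynyl]oxiran-2-yl}methanol | OC[C@@]1(CO1)C#C[Si](C)(C)C | intermediate
21 | (2R)-2-(1,3-dithian-2-ylmethyl)-4-(trimethylsilyl)but-3-yne-1,2-diol | OC[C@@](O)(CC1SCCCS1)C#C[Si](C)(C)C | intermediate
22 | (3R)-5-methoxy-3-[(trimethylsilyl)ethynyl]oxolan-3-ol, anomer mixture | C[Si](C)(C)C#C[C@]1(O)CC(OC)OC1 | intermediate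
23 | triethyl{[(3R)-5-methoxy-3-[(trimethylsilyl)ethynyl]oxolan-3-yl]oxy}silane | C[Si](C)(C)C#C[C@]1(O[Si](CC)(CC)CC)CC(OC)OC1 | intermediate
24 | lithium acetylide from 23 | [Li]C#C[C@]1(O[Si](CC)(CC)CC)CC(OC)OC1 | intermediate
25 | lithium C9-alkoxide: 16 with 9α-alkynyl side chain, 9β-OLi | C[C@@H]1C[C@H]2OC(=O)[C@@]3(C)C4(OCCO4)CC[C@@](C)([C@@H]23)[C@]1(O[Li])C#C[C@]5(O[Si](CC)(CC)CC)CC(OC)OC5 | intermediate
26 | C9 propargylic acetate: 9β-OAc, 9α-alkynyl, 3-ketal, 13-OTES, 15-OMe acetal | C[C@@H]1C[C@H]2OC(=O)[C@@]3(C)C4(OCCO4)CC[C@@](C)([C@@H]23)[C@]1(OC(C)=O)C#C[C@]5(O[Si](CC)(CC)CC)CC(OC)OC5 | intermediate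
27 | enone: C9=C11 (E), 12-ketone, 13-OTES, 3-ketal, 15-OMe acetal | C[C@@H]1C[C@H]2OC(=O)[C@@]3(C)C4(OCCO4)CC[C@@](C)([C@@H]23)/C1=C/C(=O)[C@]5(O[Si](CC)(CC)CC)CC(OC)OC5 | intermediate
28 | spiro lactol: 3,12-dione, 9α,13-epoxide, 19,6β-olide, 15-hydroxy-15,16-epoxide (C15 epimers) | C[C@@H]1C[C@H]2OC(=O)[C@@]3(C)C(=O)CC[C@@](C)([C@@H]23)[C@@]12CC(=O)[C@@]1(CC(O)OC1)O2 | intermediate
29 | CNP0143138.1: 9α,13:15,16-diepoxy-3,12-dioxolabd-14-en-19,6β-olide | C[C@@H]1C[C@H]2OC(=O)[C@@]3(C)C(=O)CC[C@@](C)([C@@H]23)[C@@]12CC(=O)[C@@]1(C=COC1)O2 | target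

**Step count and risks**

Total step count: 18. Longest linear sequence: 13 steps (steps 1–9 and 15–18); the side-chain branch is steps 10–14.

Steps most likely to fail:

Step 5. The π-facial discrimination by the pyrrolidine amide may be insufficient (the shielding model rests on an s-cis amide conformation), and electron transfer or stepwise Michael addition to the quinone may compete. Fallback: give up auxiliary control and resolve through the enantiopure side chain. The fallback sets out from 14, then obtained together with its enantiomer, ent-keto lactone F1. Methylation and ketalisation as in steps 8 and 9 give 15 and 16 along with ent-diketo lactone F2 and ent-ketal F3. Coupling with enantiopure 23 as in step 15 turns the decalin enantiomers into diastereomers, 26 and the diastereomeric acetate F4, which are separated by chromatography. The route is rejoined at 26.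

Step 16. The acyloxy shift at an alkyne flanked by two fully substituted carbons may stall, or ionisation at C9 may divert to elimination. Fallback: form C9–C11 by an aldol addition instead. The fallback sets out from 23 and 16. K2CO3 in MeOH removes the alkynyl silyl group to give terminal alkyne F5, and Markovnikov hydration (Ph3PAuNTf2, aqueous dioxane) gives methyl ketone F6. Its lithium enolate (LiN(iPr)2, THF, −78 °C, LaCl3·2LiCl) adds to the C9 ketone of 16 to give aldol F7. The aqueous HCl treatment of step 17 then ionises and dehydrates the tertiary C9 carbinol and closes the spiro ether, so the route is rejoined at 28.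

Step 18. Ionisation of the anomeric sulfonate may end in substitution by chloride, or the acid formed may degrade the enol ether. Fallback: a thermal syn-elimination under neutral conditions. The fallback sets out from 28. N-(phenylseleno)phthalimide and Bu3P convert the lactol into anomeric phenyl selenide F8. Oxidation with H2O2 gives selenoxide F9 (not isolated), which eliminates toward C14 at rt to 40 °C in the presence of iPr2NEt and gives 29.

**Further compounds**

F1 | step 5 | ent-keto lactone (enantiomer of 14) | C[C@H]1C[C@@H]2OC(=O)[C@@H]3C(=O)CC[C@](C)([C@H]23)C1=O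
F2 | step 5 | ent-diketo lactone (enantiomer of 15) | C[C@H]1C[C@@H]2OC(=O)[C@]3(C)C(=O)CC[C@](C)([C@H]23)C1=O
F3 | step 5 | ent-ketal (enantiomer of 16) | C[C@H]1C[C@@H]2OC(=O)[C@]3(C)C4(OCCO4)CC[C@](C)([C@H]23)C1=O
F4 | step 5 | diastereomeric acetate (ent-decalin joined to the (3R) side chain) | C[C@H]1C[C@@H]2OC(=O)[C@]3(C)C4(OCCO4)CC[C@](C)([C@H]23)[C@@]1(OC(C)=O)C#C[C@]5(O[Si](CC)(CC)CC)CC(OC)OC5
F5 | step 16 | triethyl{[(3R)-3-ethynyl-5-methoxyoxolan-3-yl]oxy}silane | C#C[C@]1(O[Si](CC)(CC)CC)CC(OC)OC1
F6 | step 16 | 1-[(3S)-5-methoxy-3-(triethylsilyloxy)oxolan-3-yl]ethan-1-one | CC(=O)[C@]1(O[Si](CC)(CC)CC)CC(OC)OC1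
F7 | step 16 | aldol adduct: 16 with 9β-OH and 9α-CH2C(=O)-oxolanyl side chain | C[C@@H]1C[C@H]2OC(=O)[C@@]3(C)C4(OCCO4)CC[C@@](C)([C@@H]23)[C@]1(O)CC(=O)[C@]5(O[Si](CC)(CC)CC)CC(OC)OC5
F8 | step 18 | anomeric phenyl selenide of 28 (C15–SePh) | C[C@@H]1C[C@H]2OC(=O)[C@@]3(C)C(=O)CC[C@@](C)([C@@H]23)[C@@]12CC(=O)[C@@]1(CC([Se]c3ccccc3)OC1)O2
F9 | step 18 | selenoxide of F8 | C[C@@H]1C[C@H]2OC(=O)[C@@]3(C)C(=O)CC[C@@](C)([C@@H]23)[C@@]12CC(=O)[C@@]1(CC([Se](=O)c3ccccc3)OC1)O2
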